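## Retrosynthetic overview

1. Ring B (pyran) is closed last. Its C3=C4 alkene comes from E2 elimination of a (2S,3R)-3-chromanol, which arises by 6-endo opening, with inversion, of an (R,R)-epoxide made by Shi epoxidation of an E-trisubstituted alkene; this fixes C2 of the chromene.
2. The side-chain CH2–C(Me)= bond comes from a B-alkyl Suzuki–Miyaura coupling of a ring A vinyl compound with an aryl (E)-vinyl iodide. The iodide is made from 1,5-dibromo-2,4-dimethoxybenzene by hydroxylation, MOM protection, ortho-lithiation/butynylation and hydrozirconation–iodination.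
3. Ring A (cyclohexane) is made first, by an enantioselective Diels–Alder reaction of a 1-silyloxy-2-methylbutadiene (from tiglic aldehyde) with methacrolein. It forms ring bonds C1–C2 and C5–C6 (C1 = quaternary carbon, C2 = methylidene carbon, C3 = methyl-bearing CH).
4. Enabling feature: in ring A the quaternary C1 (methyl plus chain CH2) lies between the unsubstituted C6H2 and C2. C6–C1 is therefore a 1,1-disubstituted dienophile whose formyl group becomes the first chain carbon, and C2–C5 is a butadiene whose C2 oxygen (later C=CH2) steers regiochemistry and relays configuration to C3.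
5. Ring order: A (step 2), aromatic ring C bought, B (steps 14 and 16).

Key step: step 2

Assumption (chemistry): the (S)-oxazaborolidinium ion is taken to leave the Re face at C-alpha of bound methacrolein open, as in its additions to other 2-substituted acroleins; if the sense proves opposite, the (R)-catalyst is used. Compounds 1, 3, 7, 10 and the fructose-derived ketone are taken as commercial.

## Route

Step 1
Reactants: 1 (2E)-2-methylbut-2-enal (tiglic aldehyde)
Product: 2 (1E)-2-methyl-1-[(triisopropylsilyl)oxy]buta-1,3-diene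
Conditions: TIPSOTf, Et3N, Et2O, 0 °C to rt
Reagents that add atoms: triisopropylsilyl trifluoromethanesulfonate, CC(C)[Si](OS(=O)(=O)C(F)(F)F)(C(C)C)C(C)C
Why: O-silylation of the enal and gamma-deprotonation by the amine (vinylogous soft enolisation) should give the extended silyl dienol ether, the s-trans enal leading to the 1E isomer needed for cycloaddition.

Step 2
Reactants: 2 (1E)-2-methyl-1-[(triisopropylsilyl)oxy]buta-1,3-diene; 3 2-methylprop-2-enal (methacrolein)
Product: 4 (1S,2R)-1,3-dimethyl-2-[(triisopropylsilyl)oxy]cyclohex-3-ene-1-carbaldehyde (silyloxy cis to formyl)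
Conditions: (S)-1-(2-methylphenyl)-3,3-diphenylhexahydropyrrolo[1,2-c][1,3,2]oxazaborole (20 mol %), (CF3SO2)2NH (16 mol %), CH2Cl2, −78 °C
Reagents that add atoms: none
Why: The protonated oxazaborolidine binds the s-trans enal at boron (with a formyl C–H···O contact) and the silyloxydiene adds in a concerted, asynchronous, normal-electron-demand [4+2] cycloaddition; the closest known reaction type is the oxazaborolidinium-catalysed Diels–Alder reaction of 2-substituted acroleins with oxygenated acyclic dienes. Ring A is closed by intermolecular [4+2] cycloaddition, both new sigma bonds (C1–C2 and C5–C6 of the cyclohexene) forming suprafacially on each partner. The quaternary centre C1 (S here, R in the target after the change of substituent priorities) is set by the catalyst, whose aryl groups shield the Si face at C-alpha of the bound enal so that the diene adds to the Re face. The C2 centre (R) follows from the E geometry of the dienol ether and the endo placement of the formyl group, which keeps the alpha-methyl group exo and away from the diene 2-methyl group; C2 later relays its configuration to C3 and is then erased. The step needs ortho regiochemistry, endo selectivity and one enantioface: the 1-silyloxy donor puts the largest HOMO coefficient on the unsubstituted diene terminus, which bonds to the enal beta-carbon and overrides the opposing 2-methyl effect, while the low temperature and the bulky silyl group suppress protodesilylation and a stepwise Mukaiyama–Michael path.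

Step 3
Reactants: 4 (1S,2R)-1,3-dimethyl-2-[(triisopropylsilyl)oxy]cyclohex-3-ene-1-carbaldehyde
Product: 5 (1S,2R,3R)-1,3-dimethyl-2-[(triisopropylsilyl)oxy]cyclohexane-1-carbaldehyde (formyl, silyloxy and C3 methyl all cis)
Conditions: H2 (5 bar), Rh/Al2O3 (5 wt %), EtOAc, rt
Reagents that add atoms: none
Why: Heterogeneous syn-hydrogenation should occur on the ring face opposite the allylic silyloxy group and the formyl group (both on one face), so the new C3–H is cis to the C1 methyl and C3 is set as R, with rhodium on alumina limiting double-bond migration and allylic C–O hydrogenolysis.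

Step 4
Reactants: 5 (1S,2R,3R)-1,3-dimethyl-2-[(triisopropylsilyl)oxy]cyclohexane-1-carbaldehyde
Product: 6 {[(1R,2R,6R)-2-ethenyl-2,6-dimethylcyclohexyl]oxy}tri(propan-2-yl)silane
Conditions: Ph3PCH3Br, KOt-Bu, THF, 0 °C to rt
Reagents that add atoms: methyltriphenylphosphonium bromide (as its ylide), C[P+](c1ccccc1)(c1ccccc1)c1ccccc1.[Br-]
Why: Wittig methylenation of a non-enolisable neopentyl aldehyde should proceed cleanly and cannot disturb the quaternary centre.

Step 5
Reactants: 7 1,5-dibromo-2,4-dimethoxybenzene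
Product: 8 4,6-dimethoxybenzene-1,3-diol
Conditions: Pd2(dba)3 (2 mol %), 2-(di-tert-butylphosphino)-2′,4′,6′-triisopropylbiphenyl (8 mol %), KOH, 1,4-dioxane/H2O, 100 °C, degassed; then aq. HCl
Reagents that add atoms: potassium hydroxide, [K+].[OH-]
Why: Palladium-catalysed hydroxylation of aryl bromides with a bulky biarylphosphine should replace both bromides by hydroxyl through C–O reductive elimination.

Step 6
Reactants: 8 4,6-dimethoxybenzene-1,3-diol
Product: 9 1,5-dimethoxy-2,4-bis(methoxymethoxy)benzene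
Conditions: MOMCl, i-Pr2NEt, CH2Cl2, 0 °C to rt
Reagents that add atoms: chloromethyl methyl ether, COCCl
Why: O-alkylation of both phenols (MOM protection) installs two strong ortho-directing groups around the carbon that must carry the side chain.

Step 7
Reactants: 9 1,5-dimethoxy-2,4-bis(methoxymethoxy)benzene; 10 1-bromobut-2-yne
Product: 12 3-(but-2-yn-1-yl)-1,5-dimethoxy-2,4-bis(methoxymethoxy)benzene, via aryllithium 11 (not isolated)
Conditions: n-BuLi, THF, 0 °C; then 10, −78 °C to rt
Reagents that add atoms: none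
Why: Directed ortho-metalation should occur at the carbon flanked by the two OMOM groups, and the aryllithium is alkylated at the primary propargylic bromide by SN2.

Step 8
Reactants: 12 3-(but-2-yn-1-yl)-1,5-dimethoxy-2,4-bis(methoxymethoxy)benzene
Product: 14 3-[(2E)-3-iodobut-2-en-1-yl]-1,5-dimethoxy-2,4-bis(methoxymethoxy)benzene, via alkenylzirconocene chloride 13 (not isolated)
Conditions: Cp2Zr(H)Cl (2.2 equiv), THF, 50 °C; then I2, 0 °C
Reagents that add atoms: iodine, II
Why: Syn-hydrozirconation with equilibration under excess Cp2Zr(H)Cl should place zirconium on the less hindered, methyl-bearing alkyne carbon, and iodinolysis with retention gives the E-iodide with iodine trans to the benzylic CH2 (hydrozirconation–iodination).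

Step 9
Reactants: 6 {[(1R,2R,6R)-2-ethenyl-2,6-dimethylcyclohexyl]oxy}tri(propan-2-yl)silane; 14 3-[(2E)-3-iodobut-2-en-1-yl]-1,5-dimethoxy-2,4-bis(methoxymethoxy)benzene
Product: 16 triisopropyl{[(1R,2R,6R)-2-{(3E)-5-[2,6-bis(methoxymethoxy)-3,5-dimethoxyphenyl]-3-methylpent-3-en-1-yl}-2,6-dimethylcyclohexyl]oxy}silane, via B-alkyl-9-BBN borane 15 (not isolated)
Conditions: 9-BBN-H, THF, rt; then 14, PdCl2(dppf) (5 mol %), AsPh3, Cs2CO3, DMF/H2O, rt to 45 °C
Reagents that add atoms: none
Why: 9-BBN-H should hydroborate the only alkene at its terminal carbon, and the B-alkyl Suzuki–Miyaura coupling joins the sp3 and sp2 carbons with retention of the E geometry of the iodide.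

Step 10
Reactants: 16 triisopropyl{[(1R,2R,6R)-2-{(3E)-5-[2,6-bis(methoxymethoxy)-3,5-dimethoxyphenyl]-3-methylpent-3-en-1-yl}-2,6-dimethylcyclohexyl]oxy}silane
Product: 17 (1R,2R,6R)-2-{(3E)-5-[2,6-bis(methoxymethoxy)-3,5-dimethoxyphenyl]-3-methylpent-3-en-1-yl}-2,6-dimethylcyclohexan-1-ol
Conditions: Bu4NF, THF, 50 °C
Reagents that add atoms: none
Why: Fluoride-induced desilylation should free the hindered secondary alcohol without touching the MOM ethers or the alkene.

Step 11
Reactants: 17 (1R,2R,6R)-2-{(3E)-5-[2,6-bis(methoxymethoxy)-3,5-dimethoxyphenyl]-3-methylpent-3-en-1-yl}-2,6-dimethylcyclohexan-1-ol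
Product: 18 (2R,6R)-2-{(3E)-5-[2,6-bis(methoxymethoxy)-3,5-dimethoxyphenyl]-3-methylpent-3-en-1-yl}-2,6-dimethylcyclohexan-1-one
Conditions: Dess–Martin periodinane, NaHCO3, CH2Cl2, 0 °C to rt
Reagents that add atoms: none
Why: Dess–Martin oxidation under buffered conditions should give the ketone without epimerising the adjacent C6 methyl centre.

Step 12
Reactants: 18 (2R,6R)-2-{(3E)-5-[2,6-bis(methoxymethoxy)-3,5-dimethoxyphenyl]-3-methylpent-3-en-1-yl}-2,6-dimethylcyclohexan-1-one
Product: 19 3-{(2E)-5-[(1R,3R)-1,3-dimethyl-2-methylidenecyclohexyl]-3-methylpent-2-en-1-yl}-1,5-dimethoxy-2,4-bis(methoxymethoxy)benzene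
Conditions: Cp2TiMe2 (3 equiv), toluene/THF, 70 °C, dark
Reagents that add atoms: dimethyltitanocene, C[Ti](C)(C1C=CC=C1)C1C=CC=C1
Why: Petasis methylenation through a titanium methylidene and an oxatitanacyclobutane is non-basic, so the hindered, enolisable ketone should be converted to the exocyclic alkene without epimerisation.

Step 13
Reactants: 19 3-{(2E)-5-[(1R,3R)-1,3-dimethyl-2-methylidenecyclohexyl]-3-methylpent-2-en-1-yl}-1,5-dimethoxy-2,4-bis(methoxymethoxy)benzene
Product: 20 (2R,3R)-3-{[2,6-bis(methoxymethoxy)-3,5-dimethoxyphenyl]methyl}-2-{2-[(1R,3R)-1,3-dimethyl-2-methylidenecyclohexyl]ethyl}-2-methyloxirane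
Conditions: 1,2:4,5-di-O-isopropylidene-β-D-erythro-2,3-hexodiulo-2,6-pyranose (30 mol %), KHSO5 (as 2KHSO5·KHSO4·K2SO4), K2CO3, Bu4NHSO4 (cat.), aq. Na2B4O7 buffer/MeCN/CH2(OMe)2, 0 °C
Reagents that add atoms: potassium peroxymonosulfate, [K+].[O-]S(=O)(=O)OO
Why: Shi epoxidation by the chiral dioxirane through a spiro transition state should oxidise only the electron-rich, unhindered trisubstituted alkene (the methylidene group is shielded by two substituted neighbours), and the D-fructose-derived ketone delivers oxygen to the face that gives the (R,R)-oxirane, as for other E-trisubstituted alkenes.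

Step 14
Reactants: 20 (2R,3R)-3-{[2,6-bis(methoxymethoxy)-3,5-dimethoxyphenyl]methyl}-2-{2-[(1R,3R)-1,3-dimethyl-2-methylidenecyclohexyl]ethyl}-2-methyloxirane
Product: 22 (2S,3R)-2-{2-[(1R,3R)-1,3-dimethyl-2-methylidenecyclohexyl]ethyl}-6,8-dimethoxy-2-methyl-3,4-dihydro-2H-chromene-3,5-diol, via mono-MOM chromanol 21 (not isolated)
Conditions: (±)-camphor-10-sulfonic acid (10 mol %), CH2Cl2/MeOH 20:1, −20 to 0 °C; then HCl (0.5 M in MeOH), rt
Reagents that add atoms: none
Why: Acid activation should open the epoxide 6-endo at its tertiary, cation-stabilising carbon by the ortho oxygen (the MOM cation is passed to methanol) with inversion, setting C2 of ring B as S while C3 keeps its oxygen, and acetal methanolysis then frees the second phenol; this is the acid-mediated epoxide-opening cyclisation of ortho-prenylphenol epoxides to 3-chromanols.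

Step 15
Reactants: 22 (2S,3R)-2-{2-[(1R,3R)-1,3-dimethyl-2-methylidenecyclohexyl]ethyl}-6,8-dimethoxy-2-methyl-3,4-dihydro-2H-chromene-3,5-diol
Product: 24 (2S,3R)-2-{2-[(1R,3R)-1,3-dimethyl-2-methylidenecyclohexyl]ethyl}-3-[(methanesulfonyl)oxy]-6,8-dimethoxy-2-methyl-3,4-dihydro-2H-chromen-5-yl acetate, via phenol acetate 23 (not isolated)
Conditions: Ac2O (1.05 equiv), Et3N, CH2Cl2, 0 °C; then MsCl, Et3N, 0 °C to rt
Reagents that add atoms: acetic anhydride, CC(=O)OC(C)=O; methanesulfonyl chloride, CS(=O)(=O)Cl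
Why: Under amine base without an acyl-transfer catalyst the phenol should be acetylated much faster than the neopentyl-like secondary alcohol, which is then mesylated, so the two hydroxyl groups are differentiated in one flask.

Step 16
Reactants: 24 (2S,3R)-2-{2-[(1R,3R)-1,3-dimethyl-2-methylidenecyclohexyl]ethyl}-3-[(methanesulfonyl)oxy]-6,8-dimethoxy-2-methyl-3,4-dihydro-2H-chromen-5-yl acetate
Product: 26 (2S)-2-{2-[(1R,3R)-1,3-dimethyl-2-methylidenecyclohexyl]ethyl}-6,8-dimethoxy-2-methyl-2H-chromen-5-ol (metachromin B), via chromene acetate 25 (not isolated)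
Conditions: DBU, toluene, 80 °C; then K2CO3 (cat.), MeOH, rt, argon
Reagents that add atoms: none
Why: Anti E2 elimination of the C3 mesylate can only use a benzylic C4 hydrogen (C2 is quaternary) and should give the conjugated 2H-chromene, after which methanolysis of the aryl acetate frees the phenol under basic conditions that leave C2 and the methylidene group untouched.

## Compound list

1 | (2E)-2-methylbut-2-enal (tiglic aldehyde) | C/C=C(\C)C=O | starting material
2 | (1E)-2-methyl-1-[(triisopropylsilyl)oxy]buta-1,3-diene | C=C/C(C)=C/O[Si](C(C)C)(C(C)C)C(C)C | intermediate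
3 | 2-methylprop-2-enal (methacrolein) | CC(=C)C=O | starting material
4 | (1S,2R)-1,3-dimethyl-2-[(triisopropylsilyl)oxy]cyclohex-3-ene-1-carbaldehyde | O=C[C@@]1(C)CCC=C(C)[C@H]1O[Si](C(C)C)(C(C)C)C(C)C | intermediate
5 | (1S,2R,3R)-1,3-dimethyl-2-[(triisopropylsilyl)oxy]cyclohexane-1-carbaldehyde | O=C[C@@]1(C)CCC[C@@H](C)[C@H]1O[Si](C(C)C)(C(C)C)C(C)C | intermediate
6 | {[(1R,2R,6R)-2-ethenyl-2,6-dimethylcyclohexyl]oxy}tri(propan-2-yl)silane | C=C[C@@]1(C)CCC[C@@H](C)[C@H]1O[Si](C(C)C)(C(C)C)C(C)C | intermediate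
7 | 1,5-dibromo-2,4-dimethoxybenzene | COc1cc(OC)c(Br)cc1Br | starting material
8 | 4,6-dimethoxybenzene-1,3-diol | COc1cc(OC)c(O)cc1O | intermediate
9 | 1,5-dimethoxy-2,4-bis(methoxymethoxy)benzene | COCOc1cc(OCOC)c(OC)cc1OC | intermediate
10 | 1-bromobut-2-yne | CC#CCBr | starting material
11 | [2,6-bis(methoxymethoxy)-3,5-dimethoxyphenyl]lithium | [Li]c1c(OCOC)c(OC)cc(OC)c1OCOC | intermediate
12 | 3-(but-2-yn-1-yl)-1,5-dimethoxy-2,4-bis(methoxymethoxy)benzene | CC#CCc1c(OCOC)c(OC)cc(OC)c1OCOC | intermediate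
13 | {(2E)-4-[2,6-bis(methoxymethoxy)-3,5-dimethoxyphenyl]but-2-en-2-yl}chlorobis(cyclopentadienyl)zirconium | C/C(=C\Cc1c(OCOC)c(OC)cc(OC)c1OCOC)[Zr](Cl)(C1C=CC=C1)C1C=CC=C1 | intermediate
14 | 3-[(2E)-3-iodobut-2-en-1-yl]-1,5-dimethoxy-2,4-bis(methoxymethoxy)benzene | C/C(I)=C\Cc1c(OCOC)c(OC)cc(OC)c1OCOC | intermediate
15 | B-alkyl-9-borabicyclo[3.3.1]nonane from 6 (boron on the terminal carbon of the former vinyl group; ring stereocentres as in 6) | C(C[C@@]1(C)CCC[C@@H](C)[C@H]1O[Si](C(C)C)(C(C)C)C(C)C)B1C2CCCC1CCC2 | intermediate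
16 | triisopropyl{[(1R,2R,6R)-2-{(3E)-5-[2,6-bis(methoxymethoxy)-3,5-dimethoxyphenyl]-3-methylpent-3-en-1-yl}-2,6-dimethylcyclohexyl]oxy}silane | COCOc1c(OC)cc(OC)c(OCOC)c1C/C=C(\C)CC[C@@]1(C)CCC[C@@H](C)[C@H]1O[Si](C(C)C)(C(C)C)C(C)C | intermediate
17 | (1R,2R,6R)-2-{(3E)-5-[2,6-bis(methoxymethoxy)-3,5-dimethoxyphenyl]-3-methylpent-3-en-1-yl}-2,6-dimethylcyclohexan-1-ol | COCOc1c(OC)cc(OC)c(OCOC)c1C/C=C(\C)CC[C@@]1(C)CCC[C@@H](C)[C@H]1O | intermediate
18 | (2R,6R)-2-{(3E)-5-[2,6-bis(methoxymethoxy)-3,5-dimethoxyphenyl]-3-methylpent-3-en-1-yl}-2,6-dimethylcyclohexan-1-one | COCOc1c(OC)cc(OC)c(OCOC)c1C/C=C(\C)CC[C@@]1(C)CCC[C@@H](C)C1=O | intermediate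
19 | 3-{(2E)-5-[(1R,3R)-1,3-dimethyl-2-methylidenecyclohexyl]-3-methylpent-2-en-1-yl}-1,5-dimethoxy-2,4-bis(methoxymethoxy)benzene | COCOc1c(OC)cc(OC)c(OCOC)c1C/C=C(\C)CC[C@@]1(C)CCC[C@@H](C)C1=C | intermediate
20 | (2R,3R)-3-{[2,6-bis(methoxymethoxy)-3,5-dimethoxyphenyl]methyl}-2-{2-[(1R,3R)-1,3-dimethyl-2-methylidenecyclohexyl]ethyl}-2-methyloxirane | COCOc1c(OC)cc(OC)c(OCOC)c1C[C@H]2O[C@]2(C)CC[C@@]3(C)CCC[C@@H](C)C3=C | intermediate
21 | (2S,3R)-2-{2-[(1R,3R)-1,3-dimethyl-2-methylidenecyclohexyl]ethyl}-6,8-dimethoxy-5-(methoxymethoxy)-2-methyl-3,4-dihydro-2H-chromen-3-ol | O[C@@H]1Cc2c(OCOC)c(OC)cc(OC)c2O[C@@]1(C)CC[C@@]3(C)CCC[C@@H](C)C3=C | intermediate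
22 | (2S,3R)-2-{2-[(1R,3R)-1,3-dimethyl-2-methylidenecyclohexyl]ethyl}-6,8-dimethoxy-2-methyl-3,4-dihydro-2H-chromene-3,5-diol | O[C@@H]1Cc2c(O)c(OC)cc(OC)c2O[C@@]1(C)CC[C@@]3(C)CCC[C@@H](C)C3=C | intermediate
23 | (2S,3R)-2-{2-[(1R,3R)-1,3-dimethyl-2-methylidenecyclohexyl]ethyl}-3-hydroxy-6,8-dimethoxy-2-methyl-3,4-dihydro-2H-chromen-5-yl acetate | O[C@@H]1Cc2c(OC(C)=O)c(OC)cc(OC)c2O[C@@]1(C)CC[C@@]3(C)CCC[C@@H](C)C3=C | intermediate
24 | (2S,3R)-2-{2-[(1R,3R)-1,3-dimethyl-2-methylidenecyclohexyl]ethyl}-3-[(methanesulfonyl)oxy]-6,8-dimethoxy-2-methyl-3,4-dihydro-2H-chromen-5-yl acetate | CS(=O)(=O)O[C@@H]1Cc2c(OC(C)=O)c(OC)cc(OC)c2O[C@@]1(C)CC[C@@]3(C)CCC[C@@H](C)C3=C | intermediate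
25 | (2S)-2-{2-[(1R,3R)-1,3-dimethyl-2-methylidenecyclohexyl]ethyl}-6,8-dimethoxy-2-methyl-2H-chromen-5-yl acetate | C=C1[C@H](C)CCC[C@]1(C)CC[C@@]1(C)C=Cc2c(OC(C)=O)c(OC)cc(OC)c2O1 | intermediate
26 | (2S)-2-{2-[(1R,3R)-1,3-dimethyl-2-methylidenecyclohexyl]ethyl}-6,8-dimethoxy-2-methyl-2H-chromen-5-ol (metachromin B) | C=C1[C@H](C)CCC[C@]1(C)CC[C@@]1(C)C=Cc2c(O)c(OC)cc(OC)c2O1 | target

## Step count and risks

Total steps: 16. Longest linear sequence: 12 (steps 1–4, then 9–16; the arene branch, steps 5–8 then 9–16, is equally long).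

Steps most likely to fail:

**Step 14.** While the phenol oxygen is still masked, the activated epoxide may be captured by methanol or close 5-exo at the secondary carbon, and the later acid treatment may erode the configuration at the tertiary carbon. The fallback separates deprotection from cyclisation. It sets out from 19: HCl in MeOH at rt removes both MOM groups before any epoxide exists and should give 2-{(2E)-5-[(1R,3R)-1,3-dimethyl-2-methylidenecyclohexyl]-3-methylpent-2-en-1-yl}-4,6-dimethoxybenzene-1,3-diol F1. TBSCl and imidazole in DMF convert it into the bis(tert-butyldimethylsilyl) ether F2, and Shi epoxidation under the conditions of step 13 should give the (R,R)-epoxy bis-silyl ether F3. Bu4NF buffered with AcOH in THF at 0 °C frees the epoxy resorcinol F4 without forming a phenoxide. A catalytic amount of (±)-camphor-10-sulfonic acid in CH2Cl2 at −20 °C then lets the free phenol open the epoxide 6-endo, and the route comes back at 22.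

**Step 3.** Hydrogen may be delivered to both ring faces, or the double bond may migrate before reduction, giving the wrong C3 epimer. The fallback enforces the face by a temporary cis-fused ring. It sets out from 4: NaBH4 in MeOH should give the primary alcohol F5, Bu4NF the cis-1,3-diol F6, and 2,2-dimethoxypropane with pyridinium p-toluenesulfonate the cis-fused acetonide F7. Hydrogenation over Pd/C should then occur on the convex face (the face of the angular methyl and hydrogen) and give the saturated acetonide F8. Aqueous AcOH releases the saturated diol F9, Dess–Martin periodinane oxidises both hydroxyl groups to the keto aldehyde F10, and excess Cp2TiMe2 in toluene at 70 °C methylenates both carbonyl groups to (1R,3R)-1-ethenyl-1,3-dimethyl-2-methylidenecyclohexane F11. 9-BBN-H hydroborates only the vinyl group, and coupling with 14 under the conditions of step 9 brings the route back at 19.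

**Step 2.** The strongly acidic catalyst may protodesilylate or oligomerise the silyl dienol ether, or enantiofacial discrimination may be insufficient. The fallback replaces catalyst control by resolution. It sets out from 2 and 3: heating in toluene at 80 °C without catalyst should give the endo adduct as a racemate, that is 4 together with its (1R,2S)-enantiomer F12. Condensation with (1R,2R)-N,N′-dimethyl-1,2-diphenylethane-1,2-diamine over molecular sieves in Et2O converts the two into the diastereomeric imidazolidines, the aminal of 4 F13 and the aminal of the enantiomer F14, which are separated by chromatography. Mild hydrolysis of F13 (wet silica gel or cold dilute aqueous acid) returns the route at 4.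

Further compounds
F1 | step 14 | 2-{(2E)-5-[(1R,3R)-1,3-dimethyl-2-methylidenecyclohexyl]-3-methylpent-2-en-1-yl}-4,6-dimethoxybenzene-1,3-diol | Oc1c(OC)cc(OC)c(O)c1C/C=C(\C)CC[C@@]1(C)CCC[C@@H](C)C1=C
F2 | step 14 | bis(tert-butyldimethylsilyl) ether of F1 | CC(C)(C)[Si](C)(C)Oc1c(OC)cc(OC)c(O[Si](C)(C)C(C)(C)C)c1C/C=C(\C)CC[C@@]1(C)CCC[C@@H](C)C1=C
F3 | step 14 | (2R,3R)-epoxide of F2 | CC(C)(C)[Si](C)(C)Oc1c(OC)cc(OC)c(O[Si](C)(C)C(C)(C)C)c1C[C@H]2O[C@]2(C)CC[C@@]3(C)CCC[C@@H](C)C3=C
F4 | step 14 | (2R,3R)-epoxide of F1 (free resorcinol) | Oc1c(OC)cc(OC)c(O)c1C[C@H]2O[C@]2(C)CC[C@@]3(C)CCC[C@@H](C)C3=C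
F5 | step 3 | [1,3-dimethyl-2-(triisopropylsilyloxy)cyclohex-3-en-1-yl]methanol with the ring configuration of 4 | OC[C@@]1(C)CCC=C(C)[C@H]1O[Si](C(C)C)(C(C)C)C(C)C
F6 | step 3 | 6-(hydroxymethyl)-2,6-dimethylcyclohex-2-en-1-ol, hydroxyl cis to hydroxymethyl | OC[C@@]1(C)CCC=C(C)[C@H]1O
F7 | step 3 | cis-fused acetonide of F6 | CC1(C)OC[C@@]2(C)CCC=C(C)[C@H]2O1
F8 | step 3 | saturated acetonide, new methyl centre as in 5 | CC1(C)OC[C@@]2(C)CCC[C@@H](C)[C@H]2O1
F9 | step 3 | 2-(hydroxymethyl)-2,6-dimethylcyclohexan-1-ol with the ring configuration of 5 | OC[C@@]1(C)CCC[C@@H](C)[C@H]1O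
F10 | step 3 | (1R,3R)-1,3-dimethyl-2-oxocyclohexane-1-carbaldehyde | O=C[C@@]1(C)CCC[C@@H](C)C1=O
F11 | step 3 | (1R,3R)-1-ethenyl-1,3-dimethyl-2-methylidenecyclohexane | C=C[C@@]1(C)CCC[C@@H](C)C1=C
F12 | step 2 | (1R,2S)-1,3-dimethyl-2-[(triisopropylsilyl)oxy]cyclohex-3-ene-1-carbaldehyde (enantiomer of 4) | O=C[C@]1(C)CCC=C(C)[C@@H]1O[Si](C(C)C)(C(C)C)C(C)C
F13 | step 2 | (4R,5R)-1,3-dimethyl-4,5-diphenylimidazolidine aminal of 4 | CN1C([C@@]3(C)CCC=C(C)[C@H]3O[Si](C(C)C)(C(C)C)C(C)C)N(C)[C@H](c2ccccc2)[C@H]1c1ccccc1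
F14 | step 2 | (4R,5R)-1,3-dimethyl-4,5-diphenylimidazolidine aminal of F12 | CN1C([C@]3(C)CCC=C(C)[C@@H]3O[Si](C(C)C)(C(C)C)C(C)C)N(C)[C@H](c2ccccc2)[C@H]1c1ccccc1
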